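All constants are invented; the run is a simulation.

In days, the unit this flask runs in, the free catalyst decays with a half-life of 4.38 d, which is about as long as the run of 4.0 d.

| setting | dawn | summer | winter | midnight |
|---|---|---|---|---|
| substrate | 0.020 M | 0.020 M | 0.020 M (fed, over 2.00 d) | 0.020 M |
| reagent | 0.0200 M | 0.0200 M (fed, over 2.00 d) | 0.0200 M | 0.0200 M |
| free catalyst | 0.50 mM | 0.50 mM | 0.50 mM | 0.50 mM |
| remark | a single well-mixed tank run continuously and read at steady state, 4.0 d in it on average | all but reagent at the start; reagent goes in evenly over 2.00 d, the run ends at 4.0 d | all but substrate at the start; substrate goes in evenly over 2.00 d, the run ends at 4.0 d | everything together in a closed stirred flask, run for 4.0 d |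
| time |  | 4.0 d | 4.0 d | 4.0 d |

    substrate + free catalyst ⇌ free catalyst + intermediate (K1 = 0.66, k1 = 220 M⁻¹ h⁻¹)
    reagent + free catalyst + intermediate → free catalyst + target (k2 = 790 M⁻² h⁻¹)
    free catalyst → spent catalyst (k3 = 0.0066 h⁻¹)
    target ⇌ isomer of the product (K4 = 0.85, k4 = 0.012 h⁻¹)

- the stated concentrations are those of everything mixed, before any reaction; amounts are the same in each set-up
- the feed brings no volume worth counting
- run time (summer): 4.0 d

- the set-up with the highest amount of intermediate at the outlet or at the end, in percent of the substrate put in ("none" if the first two lie within 2 percentage points) (dawn / summer / winter / midnight / none)
- amount of intermediate at the outlet or at the end, in percent of the substrate put in, dawn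
- amount of intermediate at the outlet or at the end, in percent of the substrate put in, summer
- amount of intermediate at the outlet or at the end, in percent of the substrate put in, winter
- amount of intermediate at the outlet or at the end, in percent of the substrate put in, midnight

I start from the balance of the reagent. Substrate and reagent are charged alike, so neither is the limiting reagent, and since each reagent used carries one intermediate off to target, the fraction f of reagent left is also the fraction of charged substrate still in the pool of substrate plus intermediate. In midnight the forward half-life of substrate, 0.26 d, is far shorter than the 3.7 d of intermediate by the second step, so I hold the pool in pre-equilibrium, with a share of 39.8% as intermediate. The reagent's rate then goes with the free catalyst times the square of f, and on integrating, the inverse of f grows from one in step with the time integral of the free catalyst.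

The bench rule says a catalyst comes out as it went in, so I multiply its charge by the run time and get 0.302. That rule holds while decay constant times run time is small against one, but here the product is 0.634, so I replace charge times time by the integral of the decaying free catalyst. This gives 0.223, my catalyst dose: second-step constant times share times substrate charge times that integral, with f equal to one over one plus the dose.

For midnight I get 32.5%. In summer and winter one partner arrives evenly over 2.00 d, so I count the dose of the feed period at half and get 0.159, which gives 34.3% for summer and 34.3% for winter. For the dawn tank I take the steady free catalyst as 0.306 mM, assuming it comes with the feed. With washout counted, I reckon a lower share of 37.5%, and the tank's number 0.174 times the square of f must equal the fraction of reagent lost, so f is 86.9% and dawn gives 32.5%. My two fed flasks share one figure and stand above the others, so they lie within 2 percentage points and my call is none.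

The forecast gives 31.9% for dawn, 33.9% for summer, 34.3% for winter and 32.4% for midnight, with the call none, on the ground that the “fed runs delay that drain”. My dawn stands above its figure.

The flasks give 31.9%, 34.0%, 34.3% and 32.4% in that order, and the call is none. Target and isomer of the product count together in the balance, and the isomer step changes the winter answer by nothing. The winter dose put the reagent left at 86.3%, and the reading is 88%. The neighbouring flask is winter with 0.0020 M of free catalyst, so its dose scales to 0.635, and I expect 24.3% of intermediate and 61.2% of the reagent left. That flask ends with 24.7% of intermediate and 63% of its reagent.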